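**Retrosynthetic overview** (drimane numbering: C3 ester carbinol, C4 gem-dimethyl, C5/C10 ring fusion, C8 carbinol, C9 bearing C11H2OAr, C12 the methyl on C8)
1. End game: the angelate goes on O3 last. The C8 carbinol comes from hydration of an 8(12)-methylene, the aryl ether from a Mitsunobu reaction at C11, and both handles derive from an 8-oxo 11-methyl ester.
2. Key disconnection: C6–C7 and C9–C10 (together with C4–C5) are made in one flask from open-chain (R)-6,7-epoxygeranyl bromide and the bis-silyl dienol ether of methyl acetoacetate.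
3. Enabling feature: in ring B, C8 lies between C7 and C9, and C9 carries C11. At the ketone/ester level C7–C8–C9–C11 is acetoacetate, which is nucleophilic first at C7 and then at C9. Their partners C6 and C10 flank C5 as the two ends of the allyl unit C6–C5=C10 of the still open ring A. C6 is electrophilic as the allylic bromide, and C10 becomes the cation set free when the C3–C4 epoxide closes ring A.
4. Ring order: C6–C7 first, then ring A (C4–C5), then ring B (C9–C10), all in the same operation. The coumarin rings are bought.
5. All stereocentres descend from one Shi epoxidation (C3). C5, C9 and C10 follow from the chair–chair closure, and C8 from attack anti to the axial C10 methyl.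

Key step: step 4

Assumption: the silyl dienol ether 6 and the D-fructose-derived Shi ketone are taken as commercial, and drimane numbering is also applied to the open-chain precursors.

Step 1
Reactants: 1 geranyl acetate
Product: 2 (R)-6,7-epoxygeranyl acetate
Conditions: D-fructose-derived Shi ketone (0.3 equiv), Oxone (2 KHSO5·KHSO4·K2SO4), K2CO3, Bu4NHSO4, MeCN/dimethoxymethane, aq Na2B4O7/Na2EDTA buffer, 0 °C
Reagents that add atoms: potassium peroxymonosulfate KHSO5 [K+].[O-]S(=O)(=O)OO
Why: In this Shi asymmetric epoxidation the chiral dioxirane takes the electron-rich 6,7-alkene (the 2,3-alkene is deactivated by the allylic acetate) through a spiro transition state on the face that gives the R epoxide, the later C3.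

Step 2
Reactants: 2 (R)-6,7-epoxygeranyl acetate
Product: 3 (R)-6,7-epoxygeraniol
Conditions: K2CO3 (0.2 equiv), MeOH, 0 °C to rt
Reagents that add atoms: none
Why: Base-catalysed transesterification frees the allylic alcohol and leaves the trisubstituted epoxide and the E alkene untouched.

Step 3
Reactants: 3 (R)-6,7-epoxygeraniol
Product: 5 (R)-6,7-epoxygeranyl bromide, via mesylate 4 (not isolated)
Conditions: MsCl, Et3N, CH2Cl2, −40 °C; then LiBr, THF, 0 °C
Reagents that add atoms: methanesulfonyl chloride CS(=O)(=O)Cl; lithium bromide [Li+].[Br-]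
Why: Mesylation followed by SN2 displacement with bromide is the standard mild route to allylic bromides, keeps the E geometry and tolerates the epoxide at low temperature.

Step 4
Reactants: 5 (R)-6,7-epoxygeranyl bromide; 6 1-methoxy-1,3-bis(trimethylsilyloxy)buta-1,3-diene
Product: 9 methyl (3R,5S,9S,10R)-3-hydroxy-8-oxo-12-nordriman-11-oate, via alkylated enol silane epoxide 7 (not isolated), via O3-silylated keto ester 8 (not isolated)
Conditions: 6 (1.3 equiv), AgOTf (1.1 equiv), 2,6-di-tert-butyl-4-methylpyridine (1.5 equiv), 4 Å molecular sieves, CH2Cl2, −78 to −40 °C; aq NaHCO3; then 1 M HCl, THF, 0 °C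
Reagents that add atoms: none
Why: Proposed new method: AgOTf abstracts bromide from 5 and the transoid allyl cation C6–C5–C10 is taken at its primary end C6 by the terminal carbon C7 of 6, a vinylogous SN1 alkylation that expels one equivalent of TMSOTf and leaves the C8=C9 enol silane of 7; this TMSOTf, the first oxophilic Lewis acid in the flask, silylates the epoxide oxygen, C4–O ionises with participation of the E C5=C10 alkene, the C10 cation is captured by C9 and the silyl group on O8 leaves again as TMSOTf, so that 7 to 8 is a TMSOTf-catalysed isomerisation. The closest known reaction types are the silver-assisted gamma-alkylation of silyl dienol ethers with allylic halides and the TMSOTf/hindered-pyridine promoted epoxide-initiated cation–olefin cyclisation terminated by an enol silane, and only their coupling through the liberated TMSOTf is new. Ring A closes by 6-endo attack of C5 on C4 of the opening epoxide and ring B by 6-endo attack of C9 on C10, both in chair-like arrays. C3 is carried over from the epoxide with its C–O bond intact and sits equatorial, antiperiplanar addition across the E alkene sets C5–H and C10–CH3 trans (trans-decalin), and C9 ends with the ester equatorial through the chair closure and because this beta-keto ester centre can equilibrate. The step needs (a) C6–C7 formation before epoxide opening, secured because halophilic AgOTf is the only promoter at the start and the alkene of unreacted 5 is deactivated by its allylic bromide, (b) first contact between C7 and C6 rather than C9 or C10, secured by the higher terminal nucleophilicity of 6 and the steric bias of the allyl cation, and (c) C- rather than O-termination, secured by the silyl cap on O8.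

Step 5
Reactants: 9 methyl (3R,5S,9S,10R)-3-hydroxy-8-oxo-12-nordriman-11-oate
Product: 10 methyl (3R,5S,9R,10R)-3-hydroxydrim-8(12)-en-11-oate
Conditions: Zn, CH2Br2, TiCl4, THF/CH2Cl2, 0 °C to rt
Reagents that add atoms: dibromomethane BrCBr
Why: In the Takai–Lombardo methylenation the non-basic zinc/titanium methylene reagent converts ketones in preference to esters and neither enolises nor epimerises C9.

Step 6
Reactants: 10 methyl (3R,5S,9R,10R)-3-hydroxydrim-8(12)-en-11-oate
Product: 11 (3R,5S,9R,10R)-drim-8(12)-ene-3,11-diol
Conditions: LiAlH4, THF, 0 °C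
Reagents that add atoms: none
Why: Hydride reduction of the ester gives the C11 primary alcohol without touching the isolated alkene or any stereocentre.

Step 7
Reactants: 11 (3R,5S,9R,10R)-drim-8(12)-ene-3,11-diol; 12 umbelliferone
Product: 13 7-{[(3R,5S,9R,10R)-3-hydroxydrim-8(12)-en-11-yl]oxy}coumarin
Conditions: PPh3, DIAD, THF, 0 °C to rt
Reagents that add atoms: none
Why: In this Mitsunobu etherification only the primary C11–OH is activated and displaced by the acidic phenol, because the C3–OH next to the gem-dimethyl group is too hindered to react.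

Step 8
Reactants: 13 7-{[(3R,5S,9R,10R)-3-hydroxydrim-8(12)-en-11-yl]oxy}coumarin
Product: 14 7-{[(3R,5S,8S,9R,10R)-3,8-dihydroxydriman-11-yl]oxy}coumarin
Conditions: Mn(dpm)3 (cat.), PhSiH3, O2 (1 atm), i-PrOH/CH2Cl2, 0 °C to rt
Reagents that add atoms: dioxygen O=O
Why: In the Mukaiyama hydration hydrogen atom transfer to C12 of the 1,1-disubstituted alkene gives the tertiary C8 radical, which takes up O2 from the equatorial face away from the axial C10 methyl (equatorial OH, axial CH3), while the electron-poor coumarin alkene reacts far more slowly.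

Step 9
Reactants: 14 7-{[(3R,5S,8S,9R,10R)-3,8-dihydroxydriman-11-yl]oxy}coumarin; 15 angelic acid
Product: 17 CNP0189964.2, via mixed anhydride 16 (not isolated)
Conditions: 15, 2,4,6-trichlorobenzoyl chloride, Et3N, toluene, rt; then 14, toluene, 80 °C
Reagents that add atoms: 2,4,6-trichlorobenzoyl chloride O=C(Cl)c1c(Cl)cc(Cl)cc1Cl
Why: Yamaguchi-type mixed-anhydride acylation without a nucleophilic catalyst keeps the Z geometry of the angelate and acylates the secondary C3–OH, while the tertiary C8–OH stays free.

**Compound list**
1 | geranyl acetate, (2E)-3,7-dimethylocta-2,6-dien-1-yl acetate | CC(C)=CCC/C(C)=C/COC(C)=O | starting material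
2 | (R)-6,7-epoxygeranyl acetate, (2E)-5-[(2R)-3,3-dimethyloxiran-2-yl]-3-methylpent-2-en-1-yl acetate | CC1(C)O[C@@H]1CC/C(C)=C/COC(C)=O | intermediate
3 | (R)-6,7-epoxygeraniol | CC1(C)O[C@@H]1CC/C(C)=C/CO | intermediate
4 | (R)-6,7-epoxygeranyl methanesulfonate | CC1(C)O[C@@H]1CC/C(C)=C/COS(C)(=O)=O | intermediate
5 | (R)-6,7-epoxygeranyl bromide | CC1(C)O[C@@H]1CC/C(C)=C/CBr | intermediate
6 | 1-methoxy-1,3-bis(trimethylsilyloxy)buta-1,3-diene | COC(=CC(=C)O[Si](C)(C)C)O[Si](C)(C)C | starting material
7 | methyl (6E)-9-[(2R)-3,3-dimethyloxiran-2-yl]-7-methyl-3-(trimethylsilyloxy)nona-2,6-dienoate | CC1(C)O[C@@H]1CC/C(C)=C/CCC(O[Si](C)(C)C)=CC(=O)OC | intermediate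
8 | methyl (3R,5S,9S,10R)-8-oxo-3-(trimethylsilyloxy)-12-nordriman-11-oate (trans-decalin, OSiMe3 and ester equatorial) | C[Si](C)(C)O[C@@H]1CC[C@]2(C)[C@H](CCC(=O)[C@H]2C(=O)OC)C1(C)C | intermediate
9 | methyl (3R,5S,9S,10R)-3-hydroxy-8-oxo-12-nordriman-11-oate | O[C@@H]1CC[C@]2(C)[C@H](CCC(=O)[C@H]2C(=O)OC)C1(C)C | intermediate
10 | methyl (3R,5S,9R,10R)-3-hydroxydrim-8(12)-en-11-oate | O[C@@H]1CC[C@]2(C)[C@H](CCC(=C)[C@H]2C(=O)OC)C1(C)C | intermediate
11 | (3R,5S,9R,10R)-drim-8(12)-ene-3,11-diol | O[C@@H]1CC[C@]2(C)[C@H](CCC(=C)[C@H]2CO)C1(C)C | intermediate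
12 | umbelliferone, 7-hydroxycoumarin | Oc1ccc2ccc(=O)oc2c1 | starting material
13 | 7-{[(3R,5S,9R,10R)-3-hydroxydrim-8(12)-en-11-yl]oxy}coumarin | O[C@@H]1CC[C@]2(C)[C@H](CCC(=C)[C@H]2COc2ccc3ccc(=O)oc3c2)C1(C)C | intermediate
14 | 7-{[(3R,5S,8S,9R,10R)-3,8-dihydroxydriman-11-yl]oxy}coumarin (8-OH equatorial, 8-CH3 axial) | O[C@@H]1CC[C@]2(C)[C@H](CC[C@](C)(O)[C@H]2COc2ccc3ccc(=O)oc3c2)C1(C)C | intermediate
15 | angelic acid, (Z)-2-methylbut-2-enoic acid | C/C=C(/C)C(=O)O | starting material
16 | angelic 2,4,6-trichlorobenzoic anhydride | C/C=C(/C)C(=O)OC(=O)c1c(Cl)cc(Cl)cc1Cl | intermediate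
17 | CNP0189964.2, (3R,5S,8S,9R,10R)-8-hydroxy-11-(2-oxo-2H-chromen-7-yloxy)driman-3-yl (Z)-2-methylbut-2-enoate | C/C=C(/C)C(=O)O[C@@H]1CC[C@]2(C)[C@H](CC[C@](C)(O)[C@H]2COc2ccc3ccc(=O)oc3c2)C1(C)C | target

Total step count: 9. Longest linear sequence: 9 steps (from 1 to 17).

**Steps most likely to fail**

Step 4 (Proposed new method). The order of events may break down in three ways.
- TMSOTf set free early may open the epoxide of still unalkylated 5, leading to rearrangement or premature monocyclisation.
- The allyl cation may be taken at its tertiary end.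
- The cascade may stop after ring A by proton loss.

The fallback sets out from 5 and uses known chemistry in two isolated stages. The dianion of methyl acetoacetate (NaH, then n-BuLi, THF, 0 °C) is alkylated at its terminal carbon with 5 to give methyl (6E)-9-[(2R)-3,3-dimethyloxiran-2-yl]-7-methyl-3-oxonon-6-enoate F1. This is then submitted to the established Lewis acid cyclisation of epoxy olefinic beta-keto esters (SnCl4, CH2Cl2, −78 °C) and comes back to the route at 9.

Step 8. Facial selectivity in the O2 capture by the planar C8 radical may be poor, the radical may be reduced to the alkane, or hydrogen atom transfer to the coumarin C3=C4 bond may compete.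

The fallback sets out from 10 and installs the carbinol by ionic chemistry before the coumarin is present. Epoxidation with mCPBA (NaHCO3, CH2Cl2), anti to the axial C10 methyl, gives methyl (3R,5S,8S,9S,10R)-8,12-epoxy-3-hydroxydriman-11-oate F2. LiAlH4 opens this epoxide at its CH2 terminus and reduces the ester in the same operation to (3R,5S,8S,9R,10R)-drimane-3,8,11-triol F3. Mitsunobu etherification of the primary C11–OH with 12 comes back to the route at 14.

Step 9. The slow acylation of the hindered C3–OH may allow Z to E isomerisation of the angelate or dehydration of the tertiary alcohol on heating.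

The fallback sets out from 14 and builds the Z alkene on the molecule. Carbodiimide esterification with 2-[bis(2,2,2-trifluoroethoxy)phosphoryl]propanoic acid gives the 3-O-{2-[bis(2,2,2-trifluoroethoxy)phosphoryl]propanoyl} derivative of 14 F4. Z-selective Still–Gennari olefination (KN(SiMe3)2, 18-crown-6, THF, −78 °C, acetaldehyde) comes back to the route at 17.

**Further compounds**
F1 | step 4 | methyl (6E)-9-[(2R)-3,3-dimethyloxiran-2-yl]-7-methyl-3-oxonon-6-enoate | CC1(C)O[C@@H]1CC/C(C)=C/CCC(=O)CC(=O)OC
F2 | step 8 | methyl (3R,5S,8S,9S,10R)-8,12-epoxy-3-hydroxydriman-11-oate | O[C@@H]1CC[C@]2(C)[C@H](CC[C@]3(OC3)[C@H]2C(=O)OC)C1(C)C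
F3 | step 8 | (3R,5S,8S,9R,10R)-drimane-3,8,11-triol | O[C@@H]1CC[C@]2(C)[C@H](CC[C@](C)(O)[C@H]2CO)C1(C)C
F4 | step 9 | 3-O-{2-[bis(2,2,2-trifluoroethoxy)phosphoryl]propanoyl} derivative of 14 | CC(C(=O)O[C@@H]1CC[C@]2(C)[C@H](CC[C@](C)(O)[C@H]2COc2ccc3ccc(=O)oc3c2)C1(C)C)P(=O)(OCC(F)(F)F)OCC(F)(F)F
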